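## The problem

Target 30 is a cembrane diterpenoid. A 14-membered carbocycle (C1–C14) is fused through the tetrasubstituted C1=C15 double bond to a 2,5-dihydrofuran (C1, C2, O, C16, C15), and C15 also carries the acetoxymethyl carbon C17. The macrocycle holds two E-trisubstituted alkenes (C3=C4 and C11=C12) and a trans-trisubstituted epoxide (7S,8S). The only other stereocentre is the doubly allylic ether carbon C2 (S).

C2 and the epoxide lie four ring atoms apart in a flexible ring, so neither can control the other. The epoxide therefore has to come from a reagent-controlled epoxidation of an allylic alcohol and C2 from a reagent-controlled carbonyl reduction. Both alkene geometries must be fixed by mechanism and not left to a macrocyclisation.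

The groups that will not stand rough treatment are the trisubstituted epoxide (acid, Lewis acid, hydride, cuprate), the C2–O bond flanked by two alkenes (ionisation, drift of the dihydrofuran towards a furan) and the allylic acetate. The heterocycle and the ester are therefore best installed last, under nearly neutral conditions.

Two features make a simple ring closure possible. The E-C3=C4 alkene sits next to oxygen-bearing C2, so it can pass through ring formation as a C3≡C4 triple bond and be turned afterwards into the E-methyl alkene under the direction of the C2 hydroxyl. C15 carries two oxygenated methylene groups (C16 in the ring, C17 outside it), so before the furan is closed it can be a symmetric bis(silyloxymethyl)alkylidene carbon, and the tetrasubstituted alkene then has no geometry to set.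

## Retrosynthesis

**Acetate and furan ring (30 ⇒ 29 ⇒ 28).** The acetyl–O bond and the C16–O ring bond are cut, leading through alcohol 29 to triol 28. Cutting O–C16 is preferred to cutting O–C2 because the forward closure displaces an activated primary allylic oxygen by the C2 hydroxyl and never breaks a bond at the doubly allylic stereocentre. In 28 the two hydroxymethyl groups on C15 are identical, so no alkene geometry is carried. Only the arm cis to C2 can reach it, and the other arm remains as the C17 alcohol of 29. The forward reactions (a cyclodehydration and an acylation) must be neutral enough for the epoxide.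

**E-C3=C4 and its methyl group (28 ⇒ 27 ⇒ 26 ⇒ 24).** Desilylation relates 28 to bis(silyl ether) 27. The C4–CH3 bond is cut to alkenyl iodide 26, and the alkene is taken back, through aluminate 25, to the triple bond of cycloalkynol 24. Against a direct olefin ring closure at C3=C4, the E geometry here follows from an anti addition steered by the C2 alkoxide and from a stereoretentive coupling, not from ring conformation. Compound 24 is simpler by one alkene geometry and one methyl group. The forward sequence asks that hydride adds to the alkyne before it opens the epoxide, and that the methyl group arrives by a zinc/palladium coupling and not from a cuprate.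

**The macrocycle (24 ⇒ 23 ⇒ 22).** With the C2 hydroxyl masked as triethylsilyl ether 23, the C3≡C4 bond is cut by alkyne metathesis, giving open-chain diyne 22 with two methyl caps. A closure at C2–C3 would create C2 in the ring-forming step with little control. A closure at C1=C15 or C14–C1 would have to build a tetrasubstituted centre at high dilution. The metathesis forms no stereocentre, leaves alkenes, epoxide and silyl ethers alone, and joins two sp carbons. Compound 22 is acyclic and already holds all three stereocentres. The forward reaction must favour ring closure over oligomerisation.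

**C2 and the propynyl cap (22 ⇒ 21 ⇒ 20 ⇒ 19).** Silyl ether 22 comes from alcohol 21. The C2 stereocentre is removed by going back to ynone 20, and the C2–C3 bond is cut to Weinreb amide 19 and a propynyl nucleophile. The carbonyl reduction has to tell a slender alkynyl group from a bulky tetrasubstituted alkenyl group, which is a large difference in size and suits an oxazaborolidine catalyst.

**Tetrasubstituted alkene and C14–C1 (19 ⇒ 18 ⇒ 15 + 17; 15 ⇒ 13 + 14; 17 ⇐ 16).** Amide 19 comes from ester 18. The C1=C15 bond is cut by a phosphonate olefination into phosphonate 15 and the symmetric ketone 17, which is made from dihydroxyacetone 16. Phosphonate 15 comes from bromide 13 and triethyl phosphonoacetate 14. A symmetric ketone removes the geometry question, and its two α-oxygen substituents make it electrophilic enough for an α-branched phosphonate anion, which is the demanding part of the forward reaction.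

**Western alkyne and epoxide (13 ⇒ 9 + 10; 9 ⇐ 8).** The C5–C6 bond is cut. Bromide 13 comes from epoxy alcohol 9 through triflate 12 and the lithiated form 11 of 2-butyne 10. The epoxide comes from a Sharpless epoxidation of allylic alcohol 8, which sets C7 and C8. The C6 hydroxyl is the only one that can direct epoxidation of C7=C8, and the bond formation that brings in the alkyne removes it again. The forward alkylation needs the triflate to react faster than the epoxide or the bromide.

**C14 and the geranyl chain (8 ⇐ 7 ⇐ 6 ⇐ 4 ⇐ 3 ⇐ 1).** Bromo alcohol 8 comes from bromo acetate 7, alcohol 6 (through borane 5), triene 4, enal 3 and geranyl acetate 1 (through alcohol 2). The C13–C14 bond is cut by a methylenation. Two choices of order are deliberate: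
- The hydroboration is placed before the alkyne is introduced, because a hindered borane cannot be trusted to distinguish a conjugated vinyl group from an internal alkyne.
- The allylic oxidation is placed first, where a modest return costs least and where neither epoxide nor alkyne is present.

## Roads not taken

**Alternative 1:** The cut removes C15, C16 and C17 together. O–C16 and C1=C15 are disconnected to the 14-membered α-hydroxy ketone A1 and ethyl 2-(diethoxyphosphoryl)acrylate A2. In the forward key step the C2 alkoxide of A1 adds to A2, and the phosphonate carbanion so formed olefinates the C1 ketone to give dihydrofuran ester A3. Reduction and acetylation would finish the synthesis.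
- Merits: heterocycle and tetrasubstituted alkene are made in one operation. C17 arrives at the ester level, so the two carbons on C15 are different from the start and no cyclodehydration is needed. The end-game is shorter than the chosen one.
- Weak points: in A1 the C2–H is both α to the ketone and allylic. Under the basic conditions needed to form the alkoxide, epimerisation at C2 and migration of C3=C4 into conjugation are real threats. A1 itself still needs a macrocyclisation and a method for the E-C3=C4 alkene, so the central problem is moved, not solved.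
- Comparison: in steps after ring closure this road is better. The chosen plan sets against it that C2 is never next to a carbonyl once it is stereogenic, and that one sequence delivers both the ring and the C3=C4 geometry.

**Alternative 2:** The cut is the C1–C14 bond. The precursor is enol triflate A4, a preformed dihydrofuran with the triflate on C1, a methyl ester on C15 and the whole C2–C13 chain ending in a C13=C14 vinyl group. In the forward key step the bicyclic dialkylborane of step 3 adds to the terminal vinyl group, and palladium-catalysed coupling of the C14 borane with the C1 triflate closes the 14-membered ring to ester A5.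
- Merits: both E-alkenes are made in open-chain chemistry, the tetrasubstituted alkene comes from a coupling, and only ester reduction and acetylation remain after closure. No hydride reagent has to be used near the epoxide late on.
- Weak points: the vinyl group is part of a conjugated diene and is sluggish towards the borane. In A4 and A5 the C2–H is allylic to C3=C4 and vinylogously α to the ester, so the aqueous base of the coupling invites racemisation and isomerisation towards a furan. Before the triflate is installed, C2 is α to a ketone, so even preparing A4 as one enantiomer is delicate. A macrocyclic alkyl–alkenyl coupling that makes a tetrasubstituted alkene at high dilution competes with protodeboronation and β-hydride elimination.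
- Comparison: this road is shorter after ring closure and avoids the hydroalumination, and in those respects it is better. The chosen plan offers a configurationally safe C2 and a ring closure between two unhindered sp carbons.

**Alternative 3:** The cut is the C1–C2 bond. The precursor is the 17-membered cyclic allyl propargyl ether A6, in which oxygen links C2 and C16. In the forward key step a chiral lithium amide removes a propargylic C2–H, and a [2,3]-Wittig shift contracts the ring to the 14-membered propargylic alcohol A7.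
- Merits: the large ring is closed by a simple etherification, which is more robust than any metathesis at high dilution. The contraction makes the C1–C2 bond and the C2 carbinol at once. A7 is a cycloalkynol like 24, so the directed methylation of steps 17 and 18 could follow.
- Weak points: enantiotopic deprotonation by a chiral amide base is usually only moderately selective, and here it acts on a substrate that already carries the epoxide stereocentres, so diastereomers must be expected. A strong amide base can also isomerise the trisubstituted epoxide to an allylic alcohol. In A7 the alkene is exocyclic (C15=C16) and C1 is sp3, so the double bond has to be moved to C1=C15 while C16 is oxidised, which adds several steps.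
- Comparison: the ring closure is the better one. The chosen plan sets against it the reliable catalyst-controlled reduction for C2 and the correct oxidation pattern on C15 from the outset.

Key step: step 15

Remark: atoms are numbered as in cembranes (ring C1–C14, alkylidene carbon C15, ring OCH2 C16, CH2OAc carbon C17, methyl groups C18–C20 on C4, C8 and C12). 1,3-Dihydroxyacetone is handled as its commercial dimer, which reacts as the monomer.

## Route

Step 1
Reactants: 1 geranyl acetate
Product: 3 (2E,6E)-3,7-dimethyl-8-oxoocta-2,6-dien-1-yl acetate, via 8-hydroxygeranyl acetate 2 (not isolated)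
Conditions: SeO2 (cat.), t-BuOOH, salicylic acid (cat.), CH2Cl2, rt; filter, then activated MnO2, CH2Cl2, rt
Reagents that add atoms: tert-butyl hydroperoxide, CC(C)(C)OO
Why: Allylic oxidation by SeO2 (ene reaction, then [2,3]-shift) takes place at the E-methyl of the electron-rich terminal alkene, the 2,3-alkene being deactivated by the acetate; MnO2 then converges the alcohol/aldehyde mixture on the E-enal.

Step 2
Reactants: 3 (2E,6E)-3,7-dimethyl-8-oxoocta-2,6-dien-1-yl acetate
Product: 4 (2E,6E)-3,7-dimethylnona-2,6,8-trien-1-yl acetate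
Conditions: Ph3PCH3Br, KN(SiMe3)2, THF, 0 °C; then 3, −78 → 0 °C
Reagents that add atoms: methyltriphenylphosphonium bromide, C[P+](c1ccccc1)(c1ccccc1)c1ccccc1.[Br-]
Why: Wittig methylenation; the unstabilised ylide should take the aldehyde at low temperature far faster than the acetate, and the existing alkene geometries are not touched.

Step 3
Reactants: 4 (2E,6E)-3,7-dimethylnona-2,6,8-trien-1-yl acetate
Product: 6 (2E,6E)-9-hydroxy-3,7-dimethylnona-2,6-dien-1-yl acetate, via B-alkyl-9-borabicyclononane 5 (not isolated)
Conditions: 9-borabicyclo[3.3.1]nonane, THF, 0 °C → rt; then NaBO3·4H2O, H2O, rt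
Reagents that add atoms: sodium perborate (oxygen of 6), [Na+].[Na+].O[B-]1(O)OO[B-](O)(O)OO1; 9-borabicyclo[3.3.1]nonane (boron bicycle of 5 only), B1C2CCCC1CCC2
Why: Hydroboration–oxidation; the hindered borane should add only to the monosubstituted end of the diene with boron on C9, and perborate oxidises the C–B bond mildly enough to keep the acetate. No alkyne is yet present to compete.

Step 4
Reactants: 6 (2E,6E)-9-hydroxy-3,7-dimethylnona-2,6-dien-1-yl acetate
Product: 7 (2E,6E)-9-bromo-3,7-dimethylnona-2,6-dien-1-yl acetate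
Conditions: CBr4, PPh3, CH2Cl2, 0 °C
Reagents that add atoms: carbon tetrabromide, BrC(Br)(Br)Br
Why: Appel bromination of a primary alcohol under neutral conditions; acetate and alkenes are spectators.

Step 5
Reactants: 7 (2E,6E)-9-bromo-3,7-dimethylnona-2,6-dien-1-yl acetate
Product: 8 (2E,6E)-9-bromo-3,7-dimethylnona-2,6-dien-1-ol
Conditions: K2CO3, MeOH, 0 °C
Reagents that add atoms: none
Why: Base-catalysed methanolysis of the acetate; a primary alkyl bromide should survive brief exposure to carbonate in cold methanol.

Step 6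
Reactants: 8 (2E,6E)-9-bromo-3,7-dimethylnona-2,6-dien-1-ol
Product: 9 [(2S,3S)-3-[(3E)-6-bromo-4-methylhex-3-en-1-yl]-3-methyloxiran-2-yl]methanol
Conditions: Ti(OiPr)4 (cat.), diethyl L-(+)-tartrate (cat.), t-BuOOH, 4 Å molecular sieves, CH2Cl2, −20 °C
Reagents that add atoms: tert-butyl hydroperoxide, CC(C)(C)OO
Why: Sharpless asymmetric epoxidation; only the allylic alcohol alkene is epoxidised, and the L-(+)-tartrate complex delivers oxygen to the face that gives the (2S,3S)-epoxy alcohol, which sets C7 and C8 of the target.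

Step 7
Reactants: 9 [(2S,3S)-3-[(3E)-6-bromo-4-methylhex-3-en-1-yl]-3-methyloxiran-2-yl]methanol; 10 2-butyne
Product: 13 (2S,3S)-2-[(3E)-6-bromo-4-methylhex-3-en-1-yl]-2-methyl-3-(pent-3-yn-1-yl)oxirane, via but-2-yn-1-yllithium 11 (not isolated), via epoxy triflate 12 (not isolated)
Conditions: (a) 10 (excess), n-BuLi, Me2NCH2CH2NMe2, THF, −20 → 0 °C; (b) 9, (CF3SO2)2O, 2,6-lutidine, CH2Cl2, −78 °C, rapid cold work-up; (c) crude 12 added to 11, THF, −78 °C
Reagents that add atoms: trifluoromethanesulfonic anhydride (CF3SO2 group of 12 only), O=S(=O)(OS(=O)(=O)C(F)(F)F)C(F)(F)F; n-butyllithium (lithium of 11 only), [Li]CCCC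
Why: Triflation, then SN2 alkylation of a propargylic organolithium; the primary triflate should be displaced at −78 °C well before the epoxide or the bromide reacts, and the ambident anion attacks alkyl electrophiles mainly through its CH2 end to give the 2-alkyne. The stereocentres are not involved.

Step 8
Reactants: 13 (2S,3S)-2-[(3E)-6-bromo-4-methylhex-3-en-1-yl]-2-methyl-3-(pent-3-yn-1-yl)oxirane; 14 triethyl phosphonoacetate
Product: 15 ethyl (5E)-2-(diethoxyphosphoryl)-5-methyl-8-[(2S,3S)-2-methyl-3-(pent-3-yn-1-yl)oxiran-2-yl]oct-5-enoate (both epimers at the phosphonate carbon)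
Conditions: NaH, 14 (excess), NaI (cat.), THF/DMF, 50 °C
Reagents that add atoms: none
Why: C-alkylation of a sodium phosphonoacetate with a primary bromide under iodide catalysis; excess phosphonate holds back dialkylation, and the soft carbanion should not open the trisubstituted epoxide. The new centre is a mixture and disappears in step 10.

Step 9
Reactants: 16 1,3-dihydroxyacetone
Product: 17 1,3-bis[(tert-butyldimethylsilyl)oxy]propan-2-one
Conditions: t-BuMe2SiCl, imidazole, DMF, 0 °C → rt
Reagents that add atoms: tert-butyldimethylsilyl chloride, CC(C)(C)[Si](C)(C)Cl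
Why: Silylation of both primary hydroxyls; the dimer of 16 dissociates under the conditions.

Step 10
Reactants: 15 ethyl (5E)-2-(diethoxyphosphoryl)-5-methyl-8-[(2S,3S)-2-methyl-3-(pent-3-yn-1-yl)oxiran-2-yl]oct-5-enoate; 17 1,3-bis[(tert-butyldimethylsilyl)oxy]propan-2-one
Product: 18 ethyl (5E)-2-{1,3-bis[(tert-butyldimethylsilyl)oxy]propan-2-ylidene}-5-methyl-8-[(2S,3S)-2-methyl-3-(pent-3-yn-1-yl)oxiran-2-yl]oct-5-enoate
Conditions: NaH (1 equiv), THF, 0 °C; then 17, rt → 50 °C
Reagents that add atoms: none
Why: Horner–Wadsworth–Emmons olefination; the doubly α-oxygenated ketone is electrophilic enough for an α-alkyl phosphonoacetate anion, and because its two arms are identical the tetrasubstituted alkene has no geometry to control.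

Step 11
Reactants: 18 ethyl (5E)-2-{1,3-bis[(tert-butyldimethylsilyl)oxy]propan-2-ylidene}-5-methyl-8-[(2S,3S)-2-methyl-3-(pent-3-yn-1-yl)oxiran-2-yl]oct-5-enoate
Product: 19 (5E)-2-{1,3-bis[(tert-butyldimethylsilyl)oxy]propan-2-ylidene}-N-methoxy-N,5-dimethyl-8-[(2S,3S)-2-methyl-3-(pent-3-yn-1-yl)oxiran-2-yl]oct-5-enamide
Conditions: MeNH(OMe)·HCl, iPrMgCl, THF, −20 °C → rt
Reagents that add atoms: N,O-dimethylhydroxylamine hydrochloride, CNOC.Cl
Why: Weinreb amide formation by aminolysis of the ester with the magnesium amide; the epoxide and silyl ethers should tolerate the non-nucleophilic Grignard base at low temperature.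

Step 12
Reactants: 19 (5E)-2-{1,3-bis[(tert-butyldimethylsilyl)oxy]propan-2-ylidene}-N-methoxy-N,5-dimethyl-8-[(2S,3S)-2-methyl-3-(pent-3-yn-1-yl)oxiran-2-yl]oct-5-enamide
Product: 20 (8E)-5-{1,3-bis[(tert-butyldimethylsilyl)oxy]propan-2-ylidene}-8-methyl-11-[(2S,3S)-2-methyl-3-(pent-3-yn-1-yl)oxiran-2-yl]undec-8-en-2-yn-4-one
Conditions: MeC≡CMgBr, THF, 0 °C → rt
Reagents that add atoms: 1-propynylmagnesium bromide, CC#C[Mg]Br
Why: Addition of an alkynyl Grignard reagent to a Weinreb amide; the chelated tetrahedral intermediate prevents a second addition and gives the ynone on work-up.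

Step 13
Reactants: 20 (8E)-5-{1,3-bis[(tert-butyldimethylsilyl)oxy]propan-2-ylidene}-8-methyl-11-[(2S,3S)-2-methyl-3-(pent-3-yn-1-yl)oxiran-2-yl]undec-8-en-2-yn-4-one
Product: 21 (4S,8E)-5-{1,3-bis[(tert-butyldimethylsilyl)oxy]propan-2-ylidene}-8-methyl-11-[(2S,3S)-2-methyl-3-(pent-3-yn-1-yl)oxiran-2-yl]undec-8-en-2-yn-4-ol
Conditions: (R)-2-methyl-CBS-oxazaborolidine, catecholborane, CH2Cl2, −78 °C
Reagents that add atoms: none
Why: Corey–Bakshi–Shibata reduction; the ketone binds the catalyst with the bulky tetrasubstituted alkenyl group as the large and the slender propynyl group as the small substituent, so the (R)-catalyst should deliver hydride to the face that gives the (S)-carbinol (C2). Catecholborane at −78 °C avoids hydroboration and spares the epoxide.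

Step 14
Reactants: 21 (4S,8E)-5-{1,3-bis[(tert-butyldimethylsilyl)oxy]propan-2-ylidene}-8-methyl-11-[(2S,3S)-2-methyl-3-(pent-3-yn-1-yl)oxiran-2-yl]undec-8-en-2-yn-4-ol
Product: 22 (4S,8E)-5-{1,3-bis[(tert-butyldimethylsilyl)oxy]propan-2-ylidene}-8-methyl-11-[(2S,3S)-2-methyl-3-(pent-3-yn-1-yl)oxiran-2-yl]-4-[(triethylsilyl)oxy]undec-8-en-2-yne
Conditions: Et3SiCl, imidazole, 4-(dimethylamino)pyridine (cat.), CH2Cl2, 0 °C → rt
Reagents that add atoms: chlorotriethylsilane, CC[Si](CC)(CC)Cl
Why: Silylation of the secondary alcohol with the chloride (a silyl triflate is avoided because of the epoxide); the ether hides the protic site from the alkylidyne catalyst.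

Step 15
Reactants: 22 (4S,8E)-5-{1,3-bis[(tert-butyldimethylsilyl)oxy]propan-2-ylidene}-8-methyl-11-[(2S,3S)-2-methyl-3-(pent-3-yn-1-yl)oxiran-2-yl]-4-[(triethylsilyl)oxy]undec-8-en-2-yne
Product: 23 (2S,7S,8S,11E)-16,17-bis[(tert-butyldimethylsilyl)oxy]-7,8-epoxy-2-[(triethylsilyl)oxy]-18-norcembra-1(15),11-dien-3-yne (14-membered cycloalkyne)
Conditions: Mo(≡CC6H4OMe-4)(OSiPh3)3 (cat.), 5 Å molecular sieves, toluene (0.002 M), rt → 60 °C
Reagents that add atoms: none
Why: The alkylidyne adds across the unhindered C4 alkyne to a molybdacyclobutadiene whose cycloreversion places the metal on C4; an intramolecular [2+2] addition to the C3 alkyne and a second cycloreversion release the cycloalkyne and a molybdenum ethylidyne, which re-enters the cycle with loss of 2-butyne. The closest known reaction type is ring-closing alkyne metathesis of methyl-capped diynes to macrocyclic cycloalkynes with molybdenum alkylidyne silanolate complexes, which is established for substrates with propargylic silyl ethers. The ring is closed as a metathesis macrocyclisation to a 14-membered carbocycle with the new C3≡C4 bond inside the ring. No stereocentre is formed, and the neutral aprotic medium cannot epimerise propargylic C2 or disturb C7 and C8. The step needs selectivity for triple bonds, which is inherent because a hexavalent molybdenum alkylidyne does not engage alkenes, the epoxide or silyl ethers. It also needs ring closure to win over oligomerisation, which is secured by high dilution, by the sieves that trap 2-butyne and by the reversibility of oligomer formation; the E-alkene, the trans-epoxide and sp2 C1 reduce the freedom of the chain, while a 14-membered ring holds the linear C2–C3≡C4–C5 unit without undue strain.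

Step 16
Reactants: 23 (2S,7S,8S,11E)-16,17-bis[(tert-butyldimethylsilyl)oxy]-7,8-epoxy-2-[(triethylsilyl)oxy]-18-norcembra-1(15),11-dien-3-yne
Product: 24 (2S,7S,8S,11E)-16,17-bis[(tert-butyldimethylsilyl)oxy]-7,8-epoxy-18-norcembra-1(15),11-dien-3-yn-2-ol
Conditions: pyridinium p-toluenesulfonate (cat.), MeOH/CH2Cl2, 0 °C
Reagents that add atoms: none
Why: Acid-catalysed methanolysis; a secondary triethylsilyl ether is cleaved much faster than primary tert-butyldimethylsilyl ethers, and the buffered acid at 0 °C should leave the trisubstituted epoxide intact.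

Step 17
Reactants: 24 (2S,7S,8S,11E)-16,17-bis[(tert-butyldimethylsilyl)oxy]-7,8-epoxy-18-norcembra-1(15),11-dien-3-yn-2-ol
Product: 26 (2S,3Z,7S,8S,11E)-16,17-bis[(tert-butyldimethylsilyl)oxy]-7,8-epoxy-4-iodo-18-norcembra-1(15),3,11-trien-2-ol, via cyclic vinylalanate 25 (not isolated)
Conditions: NaAlH2(OCH2CH2OMe)2, THF, 0 °C → rt; EtOAc, 0 °C; then I2, THF, −78 °C
Reagents that add atoms: iodine, II; sodium bis(2-methoxyethoxy)aluminium dihydride (aluminate part of 25 only), [Na+].COCCO[AlH2-]OCCOC
Why: Hydroxyl-directed trans-hydroalumination of a propargylic alcohol followed by iodinolysis; the alkoxyaluminate delivers hydride to C3 and aluminium to C4 within a five-membered chelate, so iodine ends on C4 cis to C2, which fixes the E geometry of the final alkene.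

Step 18
Reactants: 26 (2S,3Z,7S,8S,11E)-16,17-bis[(tert-butyldimethylsilyl)oxy]-7,8-epoxy-4-iodo-18-norcembra-1(15),3,11-trien-2-ol
Product: 27 (2S,3E,7S,8S,11E)-16,17-bis[(tert-butyldimethylsilyl)oxy]-7,8-epoxycembra-1(15),3,11-trien-2-ol
Conditions: Me2Zn (excess), Pd(PPh3)4 (cat.), THF, 0 °C → rt
Reagents that add atoms: dimethylzinc, C[Zn]C
Why: Negishi cross-coupling with retention of alkene geometry; the zinc reagent with a zerovalent palladium catalyst is chosen over a cuprate because it should not open the epoxide, and the free hydroxyl is tolerated as its zinc alkoxide.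

Step 19
Reactants: 27 (2S,3E,7S,8S,11E)-16,17-bis[(tert-butyldimethylsilyl)oxy]-7,8-epoxycembra-1(15),3,11-trien-2-ol
Product: 28 (2S,3E,7S,8S,11E)-7,8-epoxycembra-1(15),3,11-triene-2,16,17-triol
Conditions: Bu4NF, THF, 0 °C → rt
Reagents that add atoms: none
Why: Fluoride-mediated cleavage of both primary silyl ethers under basic conditions that the epoxide and the allylic alcohols tolerate.

Step 20
Reactants: 28 (2S,3E,7S,8S,11E)-7,8-epoxycembra-1(15),3,11-triene-2,16,17-triol
Product: 29 (2S,3E,7S,8S,11E)-2,16:7,8-diepoxycembra-1(15),3,11-trien-17-ol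
Conditions: PPh3, diisopropyl azodicarboxylate (1.1 equiv), THF, 0 °C → rt
Reagents that add atoms: none
Why: Mitsunobu cyclodehydration of a (Z)-but-2-ene-1,4-diol unit to a 2,5-dihydrofuran; the less hindered primary allylic hydroxyl cis to C2 is activated and displaced by the C2 hydroxyl (5-exo-tet), so C2 keeps its configuration. The trans arm cannot reach C2 and stays as the C17 alcohol.

Step 21
Reactants: 29 (2S,3E,7S,8S,11E)-2,16:7,8-diepoxycembra-1(15),3,11-trien-17-ol
Product: 30 (2S,3E,7S,8S,11E)-2,16:7,8-diepoxycembra-1(15),3,11-trien-17-yl acetate (CNP0140293.1)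
Conditions: Ac2O, pyridine, 4-(dimethylamino)pyridine (cat.), CH2Cl2, 0 °C
Reagents that add atoms: acetic anhydride, CC(=O)OC(C)=O
Why: Acylation of the primary allylic alcohol under basic conditions that leave the epoxide and the dihydrofuran alone.

## Compound list

1 | geranyl acetate | CC(C)=CCC/C(C)=C/COC(C)=O | starting material
2 | (2E,6E)-8-hydroxy-3,7-dimethylocta-2,6-dien-1-yl acetate | OC/C(C)=C/CC/C(C)=C/COC(C)=O | intermediate
3 | (2E,6E)-3,7-dimethyl-8-oxoocta-2,6-dien-1-yl acetate | O=C/C(C)=C/CC/C(C)=C/COC(C)=O | intermediate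
4 | (2E,6E)-3,7-dimethylnona-2,6,8-trien-1-yl acetate | C=C/C(C)=C/CC/C(C)=C/COC(C)=O | intermediate
5 | (2E,6E)-9-(9-borabicyclo[3.3.1]nonan-9-yl)-3,7-dimethylnona-2,6-dien-1-yl acetate | CC(=O)OC/C=C(C)/CC/C=C(C)/CCB1C2CCCC1CCC2 | intermediate
6 | (2E,6E)-9-hydroxy-3,7-dimethylnona-2,6-dien-1-yl acetate | OCC/C(C)=C/CC/C(C)=C/COC(C)=O | intermediate
7 | (2E,6E)-9-bromo-3,7-dimethylnona-2,6-dien-1-yl acetate | BrCC/C(C)=C/CC/C(C)=C/COC(C)=O | intermediate
8 | (2E,6E)-9-bromo-3,7-dimethylnona-2,6-dien-1-ol | BrCC/C(C)=C/CC/C(C)=C/CO | intermediate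
9 | [(2S,3S)-3-[(3E)-6-bromo-4-methylhex-3-en-1-yl]-3-methyloxiran-2-yl]methanol | BrCC/C(C)=C/CC[C@]1(C)O[C@H]1CO | intermediate
10 | 2-butyne | CC#CC | starting material
11 | but-2-yn-1-yllithium | [Li]CC#CC | intermediate
12 | [(2S,3S)-3-[(3E)-6-bromo-4-methylhex-3-en-1-yl]-3-methyloxiran-2-yl]methyl trifluoromethanesulfonate | BrCC/C(C)=C/CC[C@]1(C)O[C@H]1COS(=O)(=O)C(F)(F)F | intermediate
13 | (2S,3S)-2-[(3E)-6-bromo-4-methylhex-3-en-1-yl]-2-methyl-3-(pent-3-yn-1-yl)oxirane | BrCC/C(C)=C/CC[C@]1(C)O[C@H]1CCC#CC | intermediate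
14 | triethyl phosphonoacetate | CCOC(=O)CP(=O)(OCC)OCC | starting material
15 | ethyl (5E)-2-(diethoxyphosphoryl)-5-methyl-8-[(2S,3S)-2-methyl-3-(pent-3-yn-1-yl)oxiran-2-yl]oct-5-enoate (both epimers at the phosphonate carbon) | CCOC(=O)C(CC/C(C)=C/CC[C@]1(C)O[C@H]1CCC#CC)P(=O)(OCC)OCC | intermediate
16 | 1,3-dihydroxyacetone | OCC(=O)CO | starting material
17 | 1,3-bis[(tert-butyldimethylsilyl)oxy]propan-2-one | CC(C)(C)[Si](C)(C)OCC(=O)CO[Si](C)(C)C(C)(C)C | intermediate
18 | ethyl (5E)-2-{1,3-bis[(tert-butyldimethylsilyl)oxy]propan-2-ylidene}-5-methyl-8-[(2S,3S)-2-methyl-3-(pent-3-yn-1-yl)oxiran-2-yl]oct-5-enoate | CCOC(=O)C(CC/C(C)=C/CC[C@]1(C)O[C@H]1CCC#CC)=C(CO[Si](C)(C)C(C)(C)C)CO[Si](C)(C)C(C)(C)C | intermediate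
19 | (5E)-2-{1,3-bis[(tert-butyldimethylsilyl)oxy]propan-2-ylidene}-N-methoxy-N,5-dimethyl-8-[(2S,3S)-2-methyl-3-(pent-3-yn-1-yl)oxiran-2-yl]oct-5-enamide | CON(C)C(=O)C(CC/C(C)=C/CC[C@]1(C)O[C@H]1CCC#CC)=C(CO[Si](C)(C)C(C)(C)C)CO[Si](C)(C)C(C)(C)C | intermediate
20 | (8E)-5-{1,3-bis[(tert-butyldimethylsilyl)oxy]propan-2-ylidene}-8-methyl-11-[(2S,3S)-2-methyl-3-(pent-3-yn-1-yl)oxiran-2-yl]undec-8-en-2-yn-4-one | CC#CC(=O)C(CC/C(C)=C/CC[C@]1(C)O[C@H]1CCC#CC)=C(CO[Si](C)(C)C(C)(C)C)CO[Si](C)(C)C(C)(C)C | intermediate
21 | (4S,8E)-5-{1,3-bis[(tert-butyldimethylsilyl)oxy]propan-2-ylidene}-8-methyl-11-[(2S,3S)-2-methyl-3-(pent-3-yn-1-yl)oxiran-2-yl]undec-8-en-2-yn-4-ol | CC#C[C@H](O)C(CC/C(C)=C/CC[C@]1(C)O[C@H]1CCC#CC)=C(CO[Si](C)(C)C(C)(C)C)CO[Si](C)(C)C(C)(C)C | intermediate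
22 | (4S,8E)-5-{1,3-bis[(tert-butyldimethylsilyl)oxy]propan-2-ylidene}-8-methyl-11-[(2S,3S)-2-methyl-3-(pent-3-yn-1-yl)oxiran-2-yl]-4-[(triethylsilyl)oxy]undec-8-en-2-yne | CC#C[C@H](O[Si](CC)(CC)CC)C(CC/C(C)=C/CC[C@]1(C)O[C@H]1CCC#CC)=C(CO[Si](C)(C)C(C)(C)C)CO[Si](C)(C)C(C)(C)C | intermediate
23 | (2S,7S,8S,11E)-16,17-bis[(tert-butyldimethylsilyl)oxy]-7,8-epoxy-2-[(triethylsilyl)oxy]-18-norcembra-1(15),11-dien-3-yne | CC[Si](CC)(CC)O[C@H]1C#CCC[C@@H]2O[C@@]2(C)CC/C=C(C)/CCC1=C(CO[Si](C)(C)C(C)(C)C)CO[Si](C)(C)C(C)(C)C | intermediate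
24 | (2S,7S,8S,11E)-16,17-bis[(tert-butyldimethylsilyl)oxy]-7,8-epoxy-18-norcembra-1(15),11-dien-3-yn-2-ol | O[C@H]1C#CCC[C@@H]2O[C@@]2(C)CC/C=C(C)/CCC1=C(CO[Si](C)(C)C(C)(C)C)CO[Si](C)(C)C(C)(C)C | intermediate
25 | sodium alkoxy(alkenyl)bis(2-methoxyethoxy)aluminate of 24, with aluminium bridging the C2 oxygen and C4 in a five-membered ring (O–Al–C4=C3–C2) | [Na+].COCCO[Al-]1(OCCOC)O[C@H]2/C=C1/CC[C@@H]3O[C@@]3(C)CC/C=C(C)/CCC2=C(CO[Si](C)(C)C(C)(C)C)CO[Si](C)(C)C(C)(C)C | intermediate
26 | (2S,3Z,7S,8S,11E)-16,17-bis[(tert-butyldimethylsilyl)oxy]-7,8-epoxy-4-iodo-18-norcembra-1(15),3,11-trien-2-ol | O[C@H]1/C=C(I)/CC[C@@H]2O[C@@]2(C)CC/C=C(C)/CCC1=C(CO[Si](C)(C)C(C)(C)C)CO[Si](C)(C)C(C)(C)C | intermediate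
27 | (2S,3E,7S,8S,11E)-16,17-bis[(tert-butyldimethylsilyl)oxy]-7,8-epoxycembra-1(15),3,11-trien-2-ol | O[C@H]1/C=C(C)/CC[C@@H]2O[C@@]2(C)CC/C=C(C)/CCC1=C(CO[Si](C)(C)C(C)(C)C)CO[Si](C)(C)C(C)(C)C | intermediate
28 | (2S,3E,7S,8S,11E)-7,8-epoxycembra-1(15),3,11-triene-2,16,17-triol | O[C@H]1/C=C(C)/CC[C@@H]2O[C@@]2(C)CC/C=C(C)/CCC1=C(CO)CO | intermediate
29 | (2S,3E,7S,8S,11E)-2,16:7,8-diepoxycembra-1(15),3,11-trien-17-ol | OCC1=C2CC/C(C)=C/CC[C@]3(C)O[C@H]3CC/C(C)=C/[C@@H]2OC1 | intermediate
30 | (2S,3E,7S,8S,11E)-2,16:7,8-diepoxycembra-1(15),3,11-trien-17-yl acetate (CNP0140293.1) | CC(=O)OCC1=C2CC/C(C)=C/CC[C@]3(C)O[C@H]3CC/C(C)=C/[C@@H]2OC1 | target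

## Step count and least certain steps

Total step count: 21. Longest linear sequence: 20 steps (steps 1–8 and 10–21, from geranyl acetate 1 to 30); step 9 is a one-step branch.

**Step 15 (key step).** The most likely failure is oligomerisation, with cyclic dimers or open oligomers forming in place of the monomeric ring. The C3 alkyne is flanked by a silyloxy group and a tetrasubstituted alkene and may enter the cycle slowly, while the three rigid elements of the chain may disfavour the folded conformer. Slow turnover would also expose the catalyst to traces of protic impurities. The fallback closes the ring at C2–C3 by a chromium-mediated coupling of an alkynyl iodide with an aldehyde (Nozaki–Hiyama–Kishi reaction) and keeps the C3≡C4 triple bond for steps 17 and 18. It sets out from triflate 12 and returns to the route at 24.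
- 3-Lithio-1-(trimethylsilyl)propyne (from 1-(trimethylsilyl)propyne and n-BuLi) displaces the triflate to give (2S,3S)-2-[(3E)-6-bromo-4-methylhex-3-en-1-yl]-2-methyl-3-[4-(trimethylsilyl)but-3-yn-1-yl]oxirane F1.
- The conditions of steps 8 and 10 turn it into the phosphonate F2 and then the tetrasubstituted ethyl enoate F3.
- i-Bu2AlH (CH2Cl2, −78 °C) reduces the ester to the allylic alcohol F4.
- N-Iodosuccinimide with AgNO3 (cat.) in acetone exchanges silicon for iodine to give the iodoalkyne alcohol F5, and MnO2 gives the iodoalkyne enal F6.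
- CrCl2 with NiCl2 (cat.) in THF at high dilution closes the ring to the cycloalkynol F7 as a mixture of C2 epimers.
- MnO2 gives the macrocyclic ynone F8, and the oxazaborolidine reduction of step 13 converts it into cycloalkynol 24. The triethylsilyl ether is not needed on this path.

**Step 7.** The lithiated butyne is ambident, and attack through its allenyl end would give an allene isomer. The epoxy triflate may also decompose before it is alkylated. The fallback uses a propargyl anion whose silyl group blocks the allenyl mode. It sets out from triflate 12 and returns at 13. 3-Lithio-1-(trimethylsilyl)propyne gives the silyl alkyne F1 described above; K2CO3 in methanol removes the silyl group to give (2S,3S)-2-[(3E)-6-bromo-4-methylhex-3-en-1-yl]-3-(but-3-yn-1-yl)-2-methyloxirane F9; deprotonation with n-BuLi at −78 °C and methylation with iodomethane then gives 13.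

**Step 10.** The α-branched phosphonate anion is hindered and may add slowly. The ketone may be enolised instead, and excess base could move the new double bond out of conjugation towards a silyl enol ether. The fallback makes the C14–C1 bond by a palladium-catalysed alkyl–alkenyl Negishi coupling. It sets out from bromide 13 and ketone 17 and returns at 18.
- Ketone 17 and unsubstituted phosphonate 14 (NaH, THF) give ethyl 4-[(tert-butyldimethylsilyl)oxy]-3-{[(tert-butyldimethylsilyl)oxy]methyl}but-2-enoate F10.
- Bromine adds to give the dibromide F11, and triethylamine removes HBr to give the α-bromo enoate F12.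
- Zinc dust with LiCl in THF inserts into bromide 13 to give the alkylzinc bromide F13.
- Pd(OAc)2 with dicyclohexyl(2',6'-dimethoxybiphenyl-2-yl)phosphine couples F13 with F12 to give enoate 18.

**Step 13.** Poor facial selectivity is the main risk. The tetrasubstituted alkenyl group is twisted out of conjugation and both flanking groups are unsaturated, so the catalyst's size discrimination could be less clean than expected. Conjugate reduction of the ynone is a second risk. The fallback sets C2 by a carbon–carbon bond formation. It sets out from ester 18 and returns at 21. i-Bu2AlH reduces 18 to the allylic alcohol F14, MnO2 gives the enal F15, and propyne is added enantioselectively with Me2Zn and a chiral dinuclear zinc amino-alcohol (ProPhenol-type) catalyst, with the ligand enantiomer chosen for the (S)-carbinol, to give 21.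

**Step 17.** The hydride reagent may open the epoxide during the time the hydroalumination needs, and partial protonation of the alkenyl aluminate before iodination would give the iodine-free alkene. The fallback replaces aluminium hydride by a ruthenium-catalysed trans-hydrosilylation. It sets out from 24 and returns at 26. Benzyldimethylsilane with [Cp*Ru(MeCN)3]PF6 (cat.) in CH2Cl2 should add anti across the alkyne with silicon on C4, distal to the hydroxyl, giving the (Z)-alkenylsilane F16. Iododesilylation with N-iodosuccinimide (2,6-lutidine, hexafluoroisopropanol, 0 °C) proceeds with retention to give 26.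

**Step 20.** The phosphonium reagent may activate the doubly allylic C2 hydroxyl instead of the primary one. Closure would then occur with inversion at C2, or by ionisation with loss of configuration. The fallback makes the primary carbons the only possible electrophiles. It sets out from triol 28 and returns at the target 30, bypassing 29. Methanesulfonic anhydride (2 equiv) with triethylamine at −40 °C sulfonylates the two primary hydroxyls to give the bis(methanesulfonate) F17. On warming with triethylamine the C2 hydroxyl displaces the cis sulfonate to give the dihydrofuran methanesulfonate F18. Caesium acetate in DMF replaces the remaining allylic sulfonate by acetate to give 30.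

## Further compounds

F1 | step 15 | (2S,3S)-2-[(3E)-6-bromo-4-methylhex-3-en-1-yl]-2-methyl-3-[4-(trimethylsilyl)but-3-yn-1-yl]oxirane | BrCC/C(C)=C/CC[C@]1(C)O[C@H]1CCC#C[Si](C)(C)C
F2 | step 15 | ethyl (5E)-2-(diethoxyphosphoryl)-5-methyl-8-{(2S,3S)-2-methyl-3-[4-(trimethylsilyl)but-3-yn-1-yl]oxiran-2-yl}oct-5-enoate | CCOC(=O)C(CC/C(C)=C/CC[C@]1(C)O[C@H]1CCC#C[Si](C)(C)C)P(=O)(OCC)OCC
F3 | step 15 | ethyl (5E)-2-{1,3-bis[(tert-butyldimethylsilyl)oxy]propan-2-ylidene}-5-methyl-8-{(2S,3S)-2-methyl-3-[4-(trimethylsilyl)but-3-yn-1-yl]oxiran-2-yl}oct-5-enoate | CCOC(=O)C(CC/C(C)=C/CC[C@]1(C)O[C@H]1CCC#C[Si](C)(C)C)=C(CO[Si](C)(C)C(C)(C)C)CO[Si](C)(C)C(C)(C)C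
F4 | step 15 | (5E)-2-{1,3-bis[(tert-butyldimethylsilyl)oxy]propan-2-ylidene}-5-methyl-8-{(2S,3S)-2-methyl-3-[4-(trimethylsilyl)but-3-yn-1-yl]oxiran-2-yl}oct-5-en-1-ol | OCC(CC/C(C)=C/CC[C@]1(C)O[C@H]1CCC#C[Si](C)(C)C)=C(CO[Si](C)(C)C(C)(C)C)CO[Si](C)(C)C(C)(C)C
F5 | step 15 | (5E)-2-{1,3-bis[(tert-butyldimethylsilyl)oxy]propan-2-ylidene}-8-[(2S,3S)-3-(4-iodobut-3-yn-1-yl)-2-methyloxiran-2-yl]-5-methyloct-5-en-1-ol | OCC(CC/C(C)=C/CC[C@]1(C)O[C@H]1CCC#CI)=C(CO[Si](C)(C)C(C)(C)C)CO[Si](C)(C)C(C)(C)C
F6 | step 15 | (5E)-2-{1,3-bis[(tert-butyldimethylsilyl)oxy]propan-2-ylidene}-8-[(2S,3S)-3-(4-iodobut-3-yn-1-yl)-2-methyloxiran-2-yl]-5-methyloct-5-enal | O=CC(CC/C(C)=C/CC[C@]1(C)O[C@H]1CCC#CI)=C(CO[Si](C)(C)C(C)(C)C)CO[Si](C)(C)C(C)(C)C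
F7 | step 15 | (7S,8S,11E)-16,17-bis[(tert-butyldimethylsilyl)oxy]-7,8-epoxy-18-norcembra-1(15),11-dien-3-yn-2-ol, both C2 epimers | OC1C#CCC[C@@H]2O[C@@]2(C)CC/C=C(C)/CCC1=C(CO[Si](C)(C)C(C)(C)C)CO[Si](C)(C)C(C)(C)C
F8 | step 15 | (7S,8S,11E)-16,17-bis[(tert-butyldimethylsilyl)oxy]-7,8-epoxy-18-norcembra-1(15),11-dien-3-yn-2-one | O=C1C#CCC[C@@H]2O[C@@]2(C)CC/C=C(C)/CCC1=C(CO[Si](C)(C)C(C)(C)C)CO[Si](C)(C)C(C)(C)C
F9 | step 7 | (2S,3S)-2-[(3E)-6-bromo-4-methylhex-3-en-1-yl]-3-(but-3-yn-1-yl)-2-methyloxirane | BrCC/C(C)=C/CC[C@]1(C)O[C@H]1CCC#C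
F10 | step 10 | ethyl 4-[(tert-butyldimethylsilyl)oxy]-3-{[(tert-butyldimethylsilyl)oxy]methyl}but-2-enoate | CCOC(=O)C=C(CO[Si](C)(C)C(C)(C)C)CO[Si](C)(C)C(C)(C)C
F11 | step 10 | ethyl 2,3-dibromo-4-[(tert-butyldimethylsilyl)oxy]-3-{[(tert-butyldimethylsilyl)oxy]methyl}butanoate (racemic) | CCOC(=O)C(Br)C(Br)(CO[Si](C)(C)C(C)(C)C)CO[Si](C)(C)C(C)(C)C
F12 | step 10 | ethyl 2-bromo-4-[(tert-butyldimethylsilyl)oxy]-3-{[(tert-butyldimethylsilyl)oxy]methyl}but-2-enoate | CCOC(=O)C(Br)=C(CO[Si](C)(C)C(C)(C)C)CO[Si](C)(C)C(C)(C)C
F13 | step 10 | {(3E)-3-methyl-6-[(2S,3S)-2-methyl-3-(pent-3-yn-1-yl)oxiran-2-yl]hex-3-en-1-yl}zinc bromide | Br[Zn]CC/C(C)=C/CC[C@]1(C)O[C@H]1CCC#CC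
F14 | step 13 | (5E)-2-{1,3-bis[(tert-butyldimethylsilyl)oxy]propan-2-ylidene}-5-methyl-8-[(2S,3S)-2-methyl-3-(pent-3-yn-1-yl)oxiran-2-yl]oct-5-en-1-ol | OCC(CC/C(C)=C/CC[C@]1(C)O[C@H]1CCC#CC)=C(CO[Si](C)(C)C(C)(C)C)CO[Si](C)(C)C(C)(C)C
F15 | step 13 | (5E)-2-{1,3-bis[(tert-butyldimethylsilyl)oxy]propan-2-ylidene}-5-methyl-8-[(2S,3S)-2-methyl-3-(pent-3-yn-1-yl)oxiran-2-yl]oct-5-enal | O=CC(CC/C(C)=C/CC[C@]1(C)O[C@H]1CCC#CC)=C(CO[Si](C)(C)C(C)(C)C)CO[Si](C)(C)C(C)(C)C
F16 | step 17 | (2S,3Z,7S,8S,11E)-4-(benzyldimethylsilyl)-16,17-bis[(tert-butyldimethylsilyl)oxy]-7,8-epoxy-18-norcembra-1(15),3,11-trien-2-ol | O[C@H]1/C=C([Si](C)(C)Cc3ccccc3)/CC[C@@H]2O[C@@]2(C)CC/C=C(C)/CCC1=C(CO[Si](C)(C)C(C)(C)C)CO[Si](C)(C)C(C)(C)C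
F17 | step 20 | (2S,3E,7S,8S,11E)-7,8-epoxy-2-hydroxycembra-1(15),3,11-triene-16,17-diyl dimethanesulfonate | O[C@H]1/C=C(C)/CC[C@@H]2O[C@@]2(C)CC/C=C(C)/CCC1=C(COS(C)(=O)=O)COS(C)(=O)=O
F18 | step 20 | (2S,3E,7S,8S,11E)-2,16:7,8-diepoxycembra-1(15),3,11-trien-17-yl methanesulfonate | CS(=O)(=O)OCC1=C2CC/C(C)=C/CC[C@]3(C)O[C@H]3CC/C(C)=C/[C@@H]2OC1
A1 | alternative 1 | (2S,3E,7S,8S,11E)-7,8-epoxy-2-hydroxy-4,8,12-trimethylcyclotetradeca-3,11-dien-1-one | O=C1CC/C(C)=C/CC[C@]2(C)O[C@H]2CC/C(C)=C/[C@@H]1O
A2 | alternative 1 | ethyl 2-(diethoxyphosphoryl)acrylate | CCOC(=O)C(=C)P(=O)(OCC)OCC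
A3 | alternative 1 | ethyl (2S,3E,7S,8S,11E)-2,16:7,8-diepoxycembra-1(15),3,11-trien-17-oate | CCOC(=O)C1=C2CC/C(C)=C/CC[C@]3(C)O[C@H]3CC/C(C)=C/[C@@H]2OC1
A4 | alternative 2 | methyl 5-{(1E,9E)-2,10-dimethyl-5,6-epoxy-6-methyldodeca-1,9,11-trienyl}-4-(trifluoromethanesulfonyloxy)-2,5-dihydrofuran-3-carboxylate (C2 as in the target, 7S,8S-epoxide) | COC(=O)C1=C(OS(=O)(=O)C(F)(F)F)[C@H](/C=C(C)/CC[C@@H]2O[C@@]2(C)CC/C=C(C)/C=C)OC1
A5 | alternative 2 | methyl (2S,3E,7S,8S,11E)-2,16:7,8-diepoxycembra-1(15),3,11-trien-17-oate | COC(=O)C1=C2CC/C(C)=C/CC[C@]3(C)O[C@H]3CC/C(C)=C/[C@@H]2OC1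
A6 | alternative 3 | 17-membered cyclic allyl propargyl ether with the C2–O–C16 link, C3≡C4, the (7S,8S)-epoxide, the 11E alkene and a C1=C15 alkene carrying CH2OSi(t-Bu)Me2 | CC(C)(C)[Si](C)(C)OC/C1=C\CC/C(C)=C/CC[C@]2(C)O[C@H]2CCC#CCOC1
A7 | alternative 3 | 14-membered propargylic alcohol with C2 in the spatial sense of the target, C3≡C4, the (7S,8S)-epoxide, the 11E alkene and a 3-[(tert-butyldimethylsilyl)oxy]prop-1-en-2-yl branch on C1 | CC(C)(C)[Si](C)(C)OCC(=C)[C@H]1CC/C(C)=C/CC[C@]2(C)O[C@H]2CCC#C[C@@H]1O
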